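(All runs stem from a simulated flask on assumed constants, and the scatter is random.)

In a one-step world each partner makes one product, so the delta run, with 0.0475 M of partner, the limiting reagent, on 0.050 M of substrate, should end at 95.0 %, yet I read 69.1 % at 8.00 min.

| setting | delta | theta | epsilon | alpha | Thursday's | Saturday's | Tuesday's |
|---|---|---|---|---|---|---|---|
| substrate | 0.050 M | 0.050 M | 0.050 M | 0.10 M | 0.050 M | 0.050 M (fed, over 5.0 min) | 0.050 M |
| partner | 0.0475 M | 0.024 M | 0.095 M | 0.0475 M | 0.0475 M | 0.0475 M | 0.0475 M (fed, over 5.0 min) |
| remark | run made earlier | run made earlier | run made earlier | run made earlier | everything together at the start | all else is in the flask from the start; the feed brings no volume worth counting | all else is in the flask from the start; the feed brings no volume worth counting |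
| time |  |  |  |  | 12 min | 12 min | 12 min |

| run | time / min | product / % | substrate / % |
|---|---|---|---|
| delta | 0.500 | 21.6 | 78.5 |
| delta | 0.833 | 27.9 | 71.4 |
| delta | 1.33 | 40.5 | 59.0 |
| delta | 2.00 | 47.6 | 50.8 |
| delta | 3.00 | 59.0 | 43.7 |
| delta | 5.00 | 67.4 | 33.7 |
| delta | 8.00 | 69.1 | 30.8 |
| theta | 0.667 | 19.5 | 82.1 |
| theta | 2.00 | 34.9 | 65.7 |
| theta | 3.00 | 39.1 | 59.9 |
| theta | 5.00 | 41.6 | 58.0 |
| theta | 8.00 | 40.8 | 59.1 |
| theta | 10.0 | 40.8 | 58.1 |
| theta | 12.0 | 38.9 | 57.5 |
| epsilon | 1.50 | 54.1 | 46.7 |
| epsilon | 3.00 | 70.9 | 30.7 |
| epsilon | 5.00 | 80.1 | 18.5 |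
| epsilon | 6.00 | 82.4 | 16.8 |
| epsilon | 8.00 | 85.8 | 13.7 |
| epsilon | 10.0 | 89.4 | 13.0 |
| epsilon | 12.0 | 90.0 | 10.7 |
| alpha | 1.00 | 36.4 | 63.3 |
| alpha | 3.00 | 43.7 | 56.0 |
| alpha | 6.00 | 45.1 | 56.2 |
| alpha | 8.00 | 41.9 | 55.5 |
| alpha | 12.0 | 43.8 | 55.5 |

(standard deviation of a reading: 1 percentage point)



1. which flask leads in amount of product, in percent of the substrate charged ("all alike" within 1.5 percentage points) (Thursday's / Saturday's / Tuesday's / all alike)
2. how much product is there at the end, in percent of the substrate charged: Thursday's
3. how much product is there at the end, in percent of the substrate charged: Saturday's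
4. how much product is there at the end, in percent of the substrate charged: Tuesday's

I read that gap as partner lost elsewhere. Partner unaccounted for per product made reads 0.375 in delta, and this is my waste ratio. The alpha run, with twice the substrate and the same partner, reads 0.0845, less by a factor of 4.44, near the square of that doubling. So I let the ratio fall with the square of the substrate standing, taking delta's level as 0.0327 M, midway between its charge and its end.

Now I watch Saturday's slowly. In the first instants the partner is in the flask and the substrate is just starting to arrive. In the middle only part of the substrate has arrived, so I expect the substrate standing to average low over the feed and the waste ratio to be high. Near the end of the feed, the substrate that has arrived waits for whatever partner survives.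

I go round by iteration. Delta's product leaves 0.0154 M standing, which gives a ratio of 1.69 and product of 35.3 %. That swings too far, so I put back the midpoint, 52.2 %. This gives a ratio of 0.702 and product of 55.8 %, which is my figure for Saturday's. Thursday's repeats delta. Tuesday's meets each portion of partner with substrate standing high at the start, so I put it above delta's figure and in the lead.

The forecast differs, with 70 %, 70 % and 70 %, so all alike: “Feed order shouldn't matter.”

    substrate + partner → product, rate k1*[substrate]^1.5*[partner]^0.5 (k = 0.180 L mol⁻¹ s⁻¹)
    partner → decomposed reagent (k = 0.00239 s⁻¹)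

The flasks give 71.1 % for Thursday's, 52.8 % for Saturday's and 75.0 % for Tuesday's, so Tuesday's leads. The gap between Tuesday's and Saturday's, 22 percentage points, shrinks to 1.5 points once the step from partner to decomposed reagent is taken away, the largest single effect. At 12.0 min Tuesday's holds 0.00970 M of decomposed reagent, a waste ratio of 0.259, and Saturday's holds 0.0211 M, a waste ratio of 0.801, more than Tuesday's and than the 0.375 read in delta. One more flask, like Tuesday's but with 0.019 M of partner, has a waste ratio of 0.0588.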